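## Structural features

The target, 3,5-dihydroxy-2-(2,4-dihydroxy-5-methoxyphenyl)-7,8-dimethoxy-4H-chromen-4-one, is a flavonol without any stereocentre: benzene ring A is fused along C4a–C8a to the 4-pyranone ring C (O1, C2, C3, C4), and C2 carries the separate benzene ring B through the C2–C1' bond. Ring A bears four different neighbours in a row: a free hydroxyl on C5 (hydrogen-bonded to the C4 carbonyl), hydrogen on C6, methoxy groups on C7 and C8, and the ring oxygen O1 on C8a. Ring C has the enolic hydroxyl on C3, and ring B has hydroxyls on C2' and C4' and a methoxy group on C5'. Once unmasked, the 3-hydroxy-4-pyranone and the resorcinol-type ring B form an electron-rich polyphenol that is sensitive to air and base. A 5-hydroxy-7,8-dioxygenated flavone can also open and reclose under hot strong acid to the 5,6,7-isomer (Wessely–Moser rearrangement), so the last steps should be neutral. The real difficulty is not ring formation but telling oxygen atoms apart: four hydroxyls must end free beside three methyl ethers, and the two oxygens ortho to the acyl carbon C4 (on C5 and on C8a) must be distinguished, because closing ring C on the wrong one gives the 5-hydroxy-6,7-dimethoxy isomer. The key step uses the fact that C4a carries the acyl carbon C4 and its neighbour C5 carries oxygen; an aryne across C4a–C5 can take up such an ortho-acylphenol unit from a carboxylic acid in one operation, and the oxygen already on C8a, next to the triple bond, decides which end receives oxygen. A protected glycolic acid as the acid partner brings C4, C3 and the C3 oxygen together, so that ring C afterwards needs only C2 with ring B, which an aroyl group supplies.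

## Logic of the disconnections

The four free hydroxyls of 24 (on C3, C5, C2' and C4') are traced back to benzyl ethers, which gives 23. One hydrogenolysis under neutral conditions then ends the synthesis, with no acid near the ring A pattern and no reagent that could touch the methyl ethers on C7, C8 and C5'. The gain is that every sensitive phenol stays masked by one kind of group to the end. The demand is that all four benzyl groups, including the hindered ones on C3 and C2', leave without reduction of the C2–C3 double bond.

In 23 the bonds O1–C2 and C2–C3 are cut. Opening O1–C2 gives 22; cutting C2–C3 and rejoining C2 to the oxygen on C8a gives 21, in which the enolisable C3 and the aroyl carbon are held close together. The C–C bond then forms by an intramolecular acyl shift, free of the C- versus O-acylation problem of an intermolecular condensation. The gain is that ring C and the attachment of ring B are reduced to one ester bond. The demand is that only the oxygen on C8a is available, so the oxygen on C5 must be blocked beforehand, and that the ring closure of 22 uses acid mild enough for benzyl ethers.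

The ester C–O bond of 21 is cut to give 15 and 19. This is the convergent cut: it divides the molecule into a ring A ketone and a ring B acid of similar size, made separately. The demand is the acylation of a phenol that is flanked by a ketone and a methoxy group and is hydrogen-bonded.

15 goes back to 14 and then to 13 by exchange of oxygen substituents only: the hydroxyl on C8a of 15 is masked as a methoxymethyl ether (14), and the benzyl ether on C5 is removed (13). No skeletal bond is cut. The reason is that 13 is what the aryne reaction delivers, with the C5 oxygen free and the C8a oxygen masked, so two simple steps invert the roles of the two oxygens. The demand is an acetal cleavage by dilute acid that leaves the benzyl ethers and the α-benzyloxy ketone intact.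

In 13 the bonds C4–C4a and C5–O are cut, which leads to 12 and 11; 12 comes from 10 by loss of the silyl and triflate groups. The cut is made there because both bonds sit on neighbouring ring carbons and can be formed together, and because it leaves the C5 oxygen as the only free one. The gain is large: ring A is reduced to a benzene ring with three oxygen substituents and no carbon substituent, and C3, C4 and the C3 oxygen come from a bought two-carbon acid. The demand is that oxygen goes to the aryne carbon remote from the acetal oxygen and carbon to the near one, and that the acyl shift onto the aryl anion outruns its protonation.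

10 is traced to 8 by cutting the O–S bond of the triflate (9 lies between) and 8 to 5 by cutting the C–Si bond. The carbamate oxygen thus serves twice, first as the director that places silicon on the carbon between it and the acetal oxygen, then as the site of the leaving group. The gain is an aryne precursor that needs no halogen and no extra protecting group. The demand is metalation between the carbamate and the acetal and not between the carbamate and the methoxy group on the other side, and a carbamate that can be removed without harm to the aryl–silicon bond.

5 goes back to 4 by cutting the carbamate C–O bond, 4 to 2 by exchanging the phenolic C–O bond for the C–C bond to a formyl group (through 3), and 2 to 1 by removing the acetal. The reason is that 1 already has the three neighbouring oxygens in place, with the one that becomes O1 different from the other two. The demand is an oxidation in which the aryl group and not the hydride migrates.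

19 is traced to 18 (carboxyl to formyl), 18 to 17 (two benzyl C–O bonds cut) and 17 to 16 (the two hydroxyls returned to methyl ethers). 16 is a cheap aldehyde with the full oxygen pattern of ring B. The demand is a demethylation that takes the methoxy groups ortho and para to the formyl group and leaves the meta one, which the target keeps.

## Other disconnections considered

Alternative 1: The cut is O1–C2 of ring C, made as a ring expansion. The flavonol is traced to the five-membered ring of the aurone A1, (Z)-4,6,7-trimethoxy-2-[5-methoxy-2,4-bis(tosyloxy)benzylidene]benzofuran-3(2H)-one, by way of its dibromide A2. In the forward key step KOH in ethanol would open the furanone ring of A2 at its O–C2 bond, and the phenoxide set free would close on the benzylic carbon to give the flavonol A3, with ring C and the C3 hydroxyl in place.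
- In its favour: the sequence is short, uses cheap reagents and needs no organometallic or sealed-tube step. Its key step closes a ring, which the aryne step does not. On step economy it is the better of the two.
- Against it here: all three ring A oxygens are methyl ethers, so the C5 hydroxyl must be freed at the end by a Lewis acid that discriminates among the C5, C7, C8 and C5' methoxy groups while the C3 hydroxyl competes for the reagent. Acid at that stage also invites the ring A isomerisation.
- Further weaknesses: aryl tosylates would be expected to suffer in hot ethanolic KOH. The alkaline step has competing courses, namely loss of HBr back to A1 or solvolysis of the easily ionised benzylic bromide next to the electron-rich ring B. The coumaranone that precedes A1 must be made by acylation ortho to a phenol whose para position is also open.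
- Comparison: the question of which oxygen next to C4 is which is left open until a late selective demethylation, whereas the chosen plan settles it in its key step. Mechanistically the aryne insertion follows one path with its regiochemistry set by the C8a oxygen, while the course of the dibromide rearrangement would depend on the substituents of ring B.

Alternative 2: The cut removes three ring A bonds, C5–C6, C7–C8 and C8–C8a, so that ring A is built onto a finished pyranone. The forward key step is a Dötz benzannulation: the pyranonyl methoxycarbene complex of zerovalent chromium A4 would take up methoxyacetylene A5 and one CO ligand to give A6. In A6, C5 carries the methoxy group of the carbene, C7 that of the alkyne, and C8 the new hydroxyl.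
- In its favour: it is the most convergent of the four plans, since rings B and C are complete before ring A exists. Three skeletal bonds and a ring form in one step, against two bonds and no ring in the aryne step, which is a clear advantage in bond construction. The C8 oxygen emerges free and is distinguished without a protecting group.
- Against it here: it needs a stoichiometric, toxic chromium reagent made from Cr(CO)6. A4 requires a 3-benzyloxy-2-aryl-4-pyranone metalated at C5, a fragment whose preparation would probably be longer than the whole route to the aryne precursor.
- Further weaknesses: A5 is volatile and prone to polymerise. With a heteroatom-substituted alkyne the regiochemistry of insertion and the competition from cyclobutenone or furan formation are harder to foresee than with alkyl alkynes. The C4 carbonyl next to the carbene carbon can chelate the metal.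
- Comparison: after the key step the C8 hydroxyl must be methylated and the C5 methyl ether cleaved selectively, so the C5/C7/C8 problem returns as a Lewis acid step, where the chosen plan holds the C5 oxygen as a benzyl ether. On the number of steps after the key step the two plans are about equal. On the steps before it and on the predictability of the key step the chosen plan is the safer.

Alternative 3: The cut removes ring B at C1'–C2' and C5'–C6'. Ring B is built by a Diels–Alder reaction on the alkyne of the 2-ethynylchromone A7 (2-ethynyl-3,5,7,8-tetramethoxy-4H-chromen-4-one) with the bis(silyloxy)diene A8 (1,4-dimethoxy-1,3-bis(trimethylsilyloxy)buta-1,3-diene). In the forward step the nucleophilic, methoxy-bearing end of A8 would bond to the terminal alkyne carbon (the future C6') and the ketene acetal end to C1'. Acid work-up would eliminate methanol and remove the silyl groups, giving A9 with ring B aromatic.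
- In its favour: ring B arrives with its full 2',4'-dihydroxy-5'-methoxy pattern and both phenols free. The three steps that the chosen plan spends on the ring B acid, and the benzyl groups on ring B, are saved, and on this point it is the better. The regiochemistry follows from the polarisation of both partners. Its key step forms two skeletal bonds, as many as the aryne step, and closes a ring besides.
- Against it here: A7 already contains rings A and C, so the differentiation of the ring A oxygens is only moved into the synthesis of A7, where all of them are methyl ethers. The diene could also add in conjugate fashion without ring closure, or at C2 of the chromone.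
- Further weakness: the end game needs cleavage of exactly the C3 and C5 methyl ethers among five. The C5 one is assisted by chelation to the C4 carbonyl and the C3 one much less, and Lewis acid conditions endanger the C7/C8 ethers and the ring A pattern.
- Comparison: the chosen plan carries the C3 and C5 oxygens as benzyl ethers from the moment they enter and frees them by hydrogenolysis. It is longer at the ring B end and safer at the finish.

Key step: step 6

Remarks on the chemistry:
- The structures of 10 and 13 were checked against the target and are kept; 1, 11 and 16 are assumed to be bought.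
- 2 has no free hydroxyl ortho or para to its formyl group, so its oxidation to the phenol is planned as a peracid Baeyer–Villiger oxidation with formate cleavage and not under alkaline peroxide.
- The carbamate is the N-isopropyl carbamate, which directs the metalation after transient N-silylation and is removed by mild base in the flask in which the triflate is made.

## Route

Step 1
Reactants: 1 3-hydroxy-4,5-dimethoxybenzaldehyde
Product: 2 3,4-dimethoxy-5-(methoxymethoxy)benzaldehyde
Conditions: MOMCl, i-Pr2NEt, CH2Cl2, 0 °C to rt
Reagents that add atoms: chloromethyl methyl ether, COCCl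
Why: Williamson-type O-alkylation of the phenol with the chloromethyl ether under amine base; the aldehyde is inert, and the acetal later serves as lithium-chelating ortho-director and as acid-labile mask of the future C8a oxygen.

Step 2
Reactants: 2 3,4-dimethoxy-5-(methoxymethoxy)benzaldehyde
Product: 4 3,4-dimethoxy-5-(methoxymethoxy)phenol, via aryl formate 3 (not isolated)
Conditions: mCPBA, CH2Cl2, 0 °C to rt; then K2CO3, MeOH, rt
Reagents that add atoms: 3-chloroperbenzoic acid, OOC(=O)c1cccc(Cl)c1
Why: Baeyer–Villiger oxidation of an electron-rich benzaldehyde, in which the aryl group with a para methoxy substituent migrates in preference to hydride, should give the formate, which K2CO3 in methanol cleaves to the phenol; the acetal is stable to the weak carboxylic acid formed.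

Step 3
Reactants: 4 3,4-dimethoxy-5-(methoxymethoxy)phenol
Product: 5 3,4-dimethoxy-5-(methoxymethoxy)phenyl N-(propan-2-yl)carbamate
Conditions: i-PrNCO, Et3N (cat.), CH2Cl2, rt
Reagents that add atoms: isopropyl isocyanate, CC(C)N=C=O
Why: Amine-catalysed addition of the phenol to the isocyanate gives the N-monoalkyl carbamate, a strong ortho-director that can later be expelled under mild base by elimination to the isocyanate.

Step 4
Reactants: 5 3,4-dimethoxy-5-(methoxymethoxy)phenyl N-(propan-2-yl)carbamate
Product: 8 4,5-dimethoxy-3-(methoxymethoxy)-2-(trimethylsilyl)phenyl N-(propan-2-yl)carbamate, via N-silyl carbamate 6 (not isolated), via N-silyl arylsilane 7 (not isolated)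
Conditions: t-BuMe2SiOTf, TMEDA, Et2O, 0 °C to rt; then n-BuLi, TMEDA, −78 °C; then Me3SiCl, −78 °C to rt; cold aq. NaHSO4
Reagents that add atoms: chlorotrimethylsilane, C[Si](C)(C)Cl
Why: Directed ortho-metalation: the N–H is first masked as the N-silyl carbamate so that the nitrogen anion cannot fragment, and n-BuLi/TMEDA should then remove the proton between the carbamate and the methoxymethoxy group, where both groups coordinate lithium and the second acetal oxygen forms a chelate that the methoxy-flanked position cannot match. Me3SiCl traps the aryllithium, and the N–Si bond is hydrolysed on work-up.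

Step 5
Reactants: 8 4,5-dimethoxy-3-(methoxymethoxy)-2-(trimethylsilyl)phenyl N-(propan-2-yl)carbamate
Product: 10 4,5-dimethoxy-3-(methoxymethoxy)-2-(trimethylsilyl)phenyl trifluoromethanesulfonate, via silylphenol 9 (not isolated)
Conditions: DBU, Et2NH, MeCN, 40 °C; then PhNTf2, rt
Reagents that add atoms: N-phenylbis(trifluoromethanesulfonimide), O=S(=O)(N(c1ccccc1)S(=O)(=O)C(F)(F)F)C(F)(F)F
Why: DBU removes the carbamate N–H and the aryloxide is expelled (E1cB), the isocyanate being scavenged by Et2NH as a urea; the phenoxide is triflated in the same flask by PhNTf2, a mild sulfonyl donor that leaves the aryl–silicon bond and the acetal alone.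

Step 6
Reactants: 10 4,5-dimethoxy-3-(methoxymethoxy)-2-(trimethylsilyl)phenyl trifluoromethanesulfonate; 11 benzyloxyacetic acid
Product: 13 2-(benzyloxy)-1-[6-hydroxy-3,4-dimethoxy-2-(methoxymethoxy)phenyl]ethan-1-one, via aryne 12 (not isolated)
Conditions: CsF (excess), THF, 125 °C, sealed tube
Reagents that add atoms: none
Why: Fluoride attacks silicon and triflate leaves, which gives aryne 12. Caesium benzyloxyacetate should add through oxygen to the aryne carbon remote from the methoxymethoxy group (the future C5), which places the aryl anion on C4a next to the inductively withdrawing acetal oxygen; this is the usual regiochemistry of 3-alkoxyarynes, whose distortion makes the distal carbon the more electrophilic one. The aryl anion then attacks the carbonyl of the aryl ester just formed through a four-membered alkoxide, which opens to the ketone and the C5 phenoxide, so that the aryne is inserted into the C–O bond of the acid and the bonds C5–O and C4–C4a are formed. The closest known reaction type is the insertion of arynes, generated from silylaryl triflates with CsF in hot THF, into the C–O bond of carboxylic acids to give ortho-hydroxyaryl ketones. No ring is closed in the product (the four-membered ring is only a transient) and no stereocentre is formed. The step needs regioselectivity (oxygen to C5, carbon to C4a), which the acetal oxygen on C8a secures, and chemoselectivity for acyl shift over protonation of the aryl anion, which the high temperature and the excess of CsF (keeping the acid as its caesium salt) should favour. The product has the C5 hydroxyl free and the C8a oxygen masked, the differentiation of ring A on which the rest of the route depends.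

Step 7
Reactants: 13 2-(benzyloxy)-1-[6-hydroxy-3,4-dimethoxy-2-(methoxymethoxy)phenyl]ethan-1-one
Product: 14 2-(benzyloxy)-1-[6-(benzyloxy)-3,4-dimethoxy-2-(methoxymethoxy)phenyl]ethan-1-one
Conditions: BnBr, K2CO3, DMF, rt
Reagents that add atoms: benzyl bromide, BrCc1ccccc1
Why: Williamson benzylation of the chelated ortho-hydroxy ketone; it blocks the C5 oxygen so that only the C8a oxygen can later take part in ring closure, and the benzyl group leaves in the final hydrogenolysis.

Step 8
Reactants: 14 2-(benzyloxy)-1-[6-(benzyloxy)-3,4-dimethoxy-2-(methoxymethoxy)phenyl]ethan-1-one
Product: 15 2-(benzyloxy)-1-[6-(benzyloxy)-2-hydroxy-3,4-dimethoxyphenyl]ethan-1-one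
Conditions: HCl (aq.), MeOH, 50 °C
Reagents that add atoms: none
Why: Acid-catalysed acetal exchange with methanol removes the methoxymethyl group; benzyl ethers, aryl methyl ethers and the α-benzyloxy ketone are stable to dilute HCl in methanol.

Step 9
Reactants: 16 2,4,5-trimethoxybenzaldehyde
Product: 17 2,4-dihydroxy-5-methoxybenzaldehyde
Conditions: AlCl3 (excess), CH2Cl2, rt to reflux
Reagents that add atoms: none
Why: Lewis acid demethylation by AlCl3 should take the methoxy groups ortho and para to the formyl group, whose oxygens are conjugated with the complexed carbonyl (the ortho one also chelates aluminium), and leave the unactivated meta methoxy group, which is the one the target keeps.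

Step 10
Reactants: 17 2,4-dihydroxy-5-methoxybenzaldehyde
Product: 18 2,4-bis(benzyloxy)-5-methoxybenzaldehyde
Conditions: BnBr, K2CO3, DMF, 60 °C
Reagents that add atoms: benzyl bromide, BrCc1ccccc1
Why: Double Williamson etherification; warming brings the hydrogen-bonded ortho hydroxyl to full conversion.

Step 11
Reactants: 18 2,4-bis(benzyloxy)-5-methoxybenzaldehyde
Product: 19 2,4-bis(benzyloxy)-5-methoxybenzoic acid
Conditions: NaClO2, NaH2PO4, 2-methyl-2-butene, t-BuOH/H2O, rt
Reagents that add atoms: sodium chlorite, [Na+].[O-]Cl=O
Why: Pinnick oxidation is selective for the aldehyde; the alkene scavenges the hypochlorous acid that would otherwise chlorinate the electron-rich ring.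

Step 12
Reactants: 19 2,4-bis(benzyloxy)-5-methoxybenzoic acid; 15 2-(benzyloxy)-1-[6-(benzyloxy)-2-hydroxy-3,4-dimethoxyphenyl]ethan-1-one
Product: 21 3-(benzyloxy)-2-[(benzyloxy)acetyl]-5,6-dimethoxyphenyl 2,4-bis(benzyloxy)-5-methoxybenzoate, via acid chloride 20 (not isolated)
Conditions: (COCl)2, DMF (cat.), CH2Cl2, rt; then 15, Et3N, DMAP (cat.), CH2Cl2, 0 °C to rt
Reagents that add atoms: none
Why: The acid chloride is formed with oxalyl chloride under formamide catalysis and acylates the hindered, hydrogen-bonded phenol with DMAP as nucleophilic catalyst; the C8a oxygen is the only free hydroxyl, so only one ester can form.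

Step 13
Reactants: 21 3-(benzyloxy)-2-[(benzyloxy)acetyl]-5,6-dimethoxyphenyl 2,4-bis(benzyloxy)-5-methoxybenzoate
Product: 23 3,5-bis(benzyloxy)-2-[2,4-bis(benzyloxy)-5-methoxyphenyl]-7,8-dimethoxy-4H-chromen-4-one, via diketone 22 (not isolated)
Conditions: LiN(SiMe3)2 (3 equiv), THF, −78 °C to rt; then AcOH, H2SO4 (cat.), 60 °C
Reagents that add atoms: none
Why: Baker–Venkataraman rearrangement: the lithium enolate of the α-benzyloxy ketone attacks the neighbouring aryl ester through a six-membered transition state and the acyl group shifts from oxygen to C3 (C2–C3 bond). Acid then closes ring C by 6-exo-trig addition of the C8a hydroxyl to the aroyl carbonyl (O1–C2 bond) and dehydration; the C5 oxygen is benzylated, so no other mode of closure is open.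

Step 14
Reactants: 23 3,5-bis(benzyloxy)-2-[2,4-bis(benzyloxy)-5-methoxyphenyl]-7,8-dimethoxy-4H-chromen-4-one
Product: 24 3,5-dihydroxy-2-(2,4-dihydroxy-5-methoxyphenyl)-7,8-dimethoxy-4H-chromen-4-one
Conditions: H2 (1 atm), Pd/C, EtOAc/MeOH, rt
Reagents that add atoms: none
Why: Hydrogenolysis of the four benzyl ethers over palladium on carbon under neutral conditions; aryl methyl ethers are untouched, the C2–C3 double bond of the doubly aryl-conjugated vinylogous ester should be reduced far more slowly than O-benzyl bonds are cleaved, and the absence of acid excludes isomerisation of ring A.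

## Compound list

1 | 3-hydroxy-4,5-dimethoxybenzaldehyde | COc1cc(C=O)cc(O)c1OC | starting material
2 | 3,4-dimethoxy-5-(methoxymethoxy)benzaldehyde | COCOc1cc(C=O)cc(OC)c1OC | intermediate
3 | 3,4-dimethoxy-5-(methoxymethoxy)phenyl formate (not isolated) | COCOc1cc(OC=O)cc(OC)c1OC | intermediate
4 | 3,4-dimethoxy-5-(methoxymethoxy)phenol | COCOc1cc(O)cc(OC)c1OC | intermediate
5 | 3,4-dimethoxy-5-(methoxymethoxy)phenyl N-(propan-2-yl)carbamate | COCOc1cc(OC(=O)NC(C)C)cc(OC)c1OC | intermediate
6 | 3,4-dimethoxy-5-(methoxymethoxy)phenyl N-(tert-butyldimethylsilyl)-N-(propan-2-yl)carbamate (not isolated) | COCOc1cc(OC(=O)N(C(C)C)[Si](C)(C)C(C)(C)C)cc(OC)c1OC | intermediate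
7 | 4,5-dimethoxy-3-(methoxymethoxy)-2-(trimethylsilyl)phenyl N-(tert-butyldimethylsilyl)-N-(propan-2-yl)carbamate (not isolated) | COCOc1c([Si](C)(C)C)c(OC(=O)N(C(C)C)[Si](C)(C)C(C)(C)C)cc(OC)c1OC | intermediate
8 | 4,5-dimethoxy-3-(methoxymethoxy)-2-(trimethylsilyl)phenyl N-(propan-2-yl)carbamate | COCOc1c([Si](C)(C)C)c(OC(=O)NC(C)C)cc(OC)c1OC | intermediate
9 | 4,5-dimethoxy-3-(methoxymethoxy)-2-(trimethylsilyl)phenol (not isolated) | COCOc1c([Si](C)(C)C)c(O)cc(OC)c1OC | intermediate
10 | 4,5-dimethoxy-3-(methoxymethoxy)-2-(trimethylsilyl)phenyl trifluoromethanesulfonate | C[Si](C)(C)c1c(OS(=O)(=O)C(F)(F)F)cc(OC)c(OC)c1OCOC | intermediate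
11 | benzyloxyacetic acid | OC(=O)COCc1ccccc1 | starting material
12 | 4,5-dimethoxy-3-(methoxymethoxy)benzyne (1,2-didehydrobenzene; not isolated) | COCOC1=C(OC)C(OC)=CC#C1 | intermediate
13 | 2-(benzyloxy)-1-[6-hydroxy-3,4-dimethoxy-2-(methoxymethoxy)phenyl]ethan-1-one | O=C(COCc1ccccc1)c1c(O)cc(OC)c(OC)c1OCOC | intermediate
14 | 2-(benzyloxy)-1-[6-(benzyloxy)-3,4-dimethoxy-2-(methoxymethoxy)phenyl]ethan-1-one | O=C(COCc1ccccc1)c1c(OCc2ccccc2)cc(OC)c(OC)c1OCOC | intermediate
15 | 2-(benzyloxy)-1-[6-(benzyloxy)-2-hydroxy-3,4-dimethoxyphenyl]ethan-1-one | O=C(COCc1ccccc1)c1c(OCc2ccccc2)cc(OC)c(OC)c1O | intermediate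
16 | 2,4,5-trimethoxybenzaldehyde | COc1cc(OC)c(C=O)cc1OC | starting material
17 | 2,4-dihydroxy-5-methoxybenzaldehyde | COc1cc(C=O)c(O)cc1O | intermediate
18 | 2,4-bis(benzyloxy)-5-methoxybenzaldehyde | COc1cc(C=O)c(OCc2ccccc2)cc1OCc1ccccc1 | intermediate
19 | 2,4-bis(benzyloxy)-5-methoxybenzoic acid | COc1cc(C(=O)O)c(OCc2ccccc2)cc1OCc1ccccc1 | intermediate
20 | 2,4-bis(benzyloxy)-5-methoxybenzoyl chloride (not isolated) | COc1cc(C(=O)Cl)c(OCc2ccccc2)cc1OCc1ccccc1 | intermediate
21 | 3-(benzyloxy)-2-[(benzyloxy)acetyl]-5,6-dimethoxyphenyl 2,4-bis(benzyloxy)-5-methoxybenzoate | O=C(COCc1ccccc1)c1c(OCc2ccccc2)cc(OC)c(OC)c1OC(=O)c1cc(OC)c(OCc2ccccc2)cc1OCc1ccccc1 | intermediate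
22 | 2-(benzyloxy)-1-[6-(benzyloxy)-2-hydroxy-3,4-dimethoxyphenyl]-3-[2,4-bis(benzyloxy)-5-methoxyphenyl]propane-1,3-dione (racemic at C2, in equilibrium with its enol; not isolated) | O=C(C(OCc1ccccc1)C(=O)c1cc(OC)c(OCc2ccccc2)cc1OCc1ccccc1)c1c(OCc2ccccc2)cc(OC)c(OC)c1O | intermediate
23 | 3,5-bis(benzyloxy)-2-[2,4-bis(benzyloxy)-5-methoxyphenyl]-7,8-dimethoxy-4H-chromen-4-one | COc1cc(-c2oc3c(OC)c(OC)cc(OCc4ccccc4)c3c(=O)c2OCc2ccccc2)c(OCc2ccccc2)cc1OCc1ccccc1 | intermediate
24 | 3,5-dihydroxy-2-(2,4-dihydroxy-5-methoxyphenyl)-7,8-dimethoxy-4H-chromen-4-one | COc1cc(-c2oc3c(OC)c(OC)cc(O)c3c(=O)c2O)c(O)cc1O | target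

## Step count and least certain steps

Total: 14 steps. Longest linear sequence: 11 steps (steps 1–8 and 12–14); the ring B acid 19 takes 3 steps (9–11) and joins at step 12.

**Step 6 (key step).** The most likely failure is protonation of the aryl anion on C4a before it reaches the ester carbonyl, which stops the sequence at simple O-arylation of the acid. Erosion of the regioselectivity of addition and slow loss of the acetal at 125 °C are lesser concerns. The fallback sets out from 5 (with 11 as source of the side chain), returns at 13, and avoids the aryne.
- 11 is converted with N,O-dimethylhydroxylamine hydrochloride and carbonyldiimidazole into 2-(benzyloxy)-N-methoxy-N-methylacetamide F1.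
- 5 is N-silylated and lithiated as in step 4 (through 6), and the aryllithium is acylated with F1. This gives 2-[(benzyloxy)acetyl]-4,5-dimethoxy-3-(methoxymethoxy)phenyl N-(tert-butyldimethylsilyl)-N-(propan-2-yl)carbamate F2, which is not isolated and loses its N-silyl group on work-up to give 2-[(benzyloxy)acetyl]-4,5-dimethoxy-3-(methoxymethoxy)phenyl N-(propan-2-yl)carbamate F3.
- DBU and Et2NH in MeCN then remove the carbamate and give 13.
- Both stages are known reaction types: directed ortho-metalation with acylation by an N-methoxy-N-methylamide, and base cleavage of an N-monoalkyl carbamate.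

**Step 4.** The most likely failure is metalation at the other ortho position of the carbamate, the one flanked by a methoxy group, so that silicon enters on the wrong carbon. Attack of the silyl triflate on the acetal during N-silylation is a second risk. The fallback sets out from 1 and returns at 10. Regiochemistry is fixed by electrophilic substitution instead of metalation, and silicon is brought in by halogen–lithium exchange.
- 1 is brominated (Br2, NaOAc, AcOH) ortho to its free hydroxyl, between hydroxyl and formyl group, the position that the lower homologue isovanillin is known to prefer. This gives 2-bromo-3-hydroxy-4,5-dimethoxybenzaldehyde F4.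
- Methoxymethylation as in step 1 gives 2-bromo-4,5-dimethoxy-3-(methoxymethoxy)benzaldehyde F5.
- Baeyer–Villiger oxidation with mCPBA gives 2-bromo-4,5-dimethoxy-3-(methoxymethoxy)phenyl formate F6, and methanolysis gives 2-bromo-4,5-dimethoxy-3-(methoxymethoxy)phenol F7.
- Hexamethyldisilazane converts F7 into [2-bromo-4,5-dimethoxy-3-(methoxymethoxy)phenoxy]trimethylsilane F8.
- n-BuLi in THF at −78 °C then effects bromine–lithium exchange and a retro-Brook shift of silicon from oxygen to carbon. The lithium salt of 9 so formed is triflated with Tf2O to give 10.

**Step 13.** The most likely failure is a slow O-to-C acyl shift, because the ester carbonyl is shielded by the ortho benzyloxy group and deactivated by the electron-rich ring, with cleavage of the ester back to 15 as the competing process. Partial loss of the C5 benzyl group in the acid stage would be harmless, since it converges in step 14. The fallback sets out from 15 and 18 and returns at 23. The C2–C3 bond is made by aldol condensation with the more electrophilic aldehyde instead of acyl transfer.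
- Claisen–Schmidt condensation (KOH, EtOH) gives (Z)-2-(benzyloxy)-1-[6-(benzyloxy)-2-hydroxy-3,4-dimethoxyphenyl]-3-[2,4-bis(benzyloxy)-5-methoxyphenyl]prop-2-en-1-one F9.
- Oxidative cyclisation with catalytic I2 in DMSO at about 110 °C (oxa-Michael closure, then dehydrogenation) closes ring C and gives 23.

**Step 9.** The most likely failure is incomplete cleavage that stops at the mono-phenol, or over-cleavage that also takes the C5 methoxy group. The fallback sets out from 16 and returns at 17. It divides the task into two demethylations with different mechanisms.
- BCl3 (1 equiv) in CH2Cl2 at −78 to 0 °C removes only the chelated ortho methyl group and gives 2-hydroxy-4,5-dimethoxybenzaldehyde F10.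
- NaSEt in DMF at 100 °C then removes, by SN2 attack on carbon, the methyl of the methoxy group para to the formyl group, whose aryloxide is the better leaving group, and gives 17.

**Step 14.** The most likely failure is incomplete cleavage of the hindered benzyl ethers on C3 and C2' as the partly deprotected phenols bind to the catalyst, or slow reduction of the pyranone double bond on prolonged exposure. Air oxidation of the free flavonol during work-up is a further risk. The fallback sets out from 23 and returns at 24 in one operation and makes no new compound: BCl3 with pentamethylbenzene as cation scavenger in CH2Cl2 at −78 °C, a Lewis acid debenzylation at a temperature at which aryl methyl ethers and the ring A pattern should be safe.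

## Further compounds

F1 | step 6 | 2-(benzyloxy)-N-methoxy-N-methylacetamide | CON(C)C(=O)COCc1ccccc1
F2 | step 6 | 2-[(benzyloxy)acetyl]-4,5-dimethoxy-3-(methoxymethoxy)phenyl N-(tert-butyldimethylsilyl)-N-(propan-2-yl)carbamate | O=C(COCc1ccccc1)c1c(OC(=O)N(C(C)C)[Si](C)(C)C(C)(C)C)cc(OC)c(OC)c1OCOC
F3 | step 6 | 2-[(benzyloxy)acetyl]-4,5-dimethoxy-3-(methoxymethoxy)phenyl N-(propan-2-yl)carbamate | O=C(COCc1ccccc1)c1c(OC(=O)NC(C)C)cc(OC)c(OC)c1OCOC
F4 | step 4 | 2-bromo-3-hydroxy-4,5-dimethoxybenzaldehyde | COc1cc(C=O)c(Br)c(O)c1OC
F5 | step 4 | 2-bromo-4,5-dimethoxy-3-(methoxymethoxy)benzaldehyde | COCOc1c(Br)c(C=O)cc(OC)c1OC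
F6 | step 4 | 2-bromo-4,5-dimethoxy-3-(methoxymethoxy)phenyl formate | COCOc1c(Br)c(OC=O)cc(OC)c1OC
F7 | step 4 | 2-bromo-4,5-dimethoxy-3-(methoxymethoxy)phenol | COCOc1c(Br)c(O)cc(OC)c1OC
F8 | step 4 | [2-bromo-4,5-dimethoxy-3-(methoxymethoxy)phenoxy]trimethylsilane | COCOc1c(Br)c(O[Si](C)(C)C)cc(OC)c1OC
F9 | step 13 | (Z)-2-(benzyloxy)-1-[6-(benzyloxy)-2-hydroxy-3,4-dimethoxyphenyl]-3-[2,4-bis(benzyloxy)-5-methoxyphenyl]prop-2-en-1-one | O=C(/C(OCc1ccccc1)=C/c1cc(OC)c(OCc2ccccc2)cc1OCc1ccccc1)c1c(OCc2ccccc2)cc(OC)c(OC)c1O
F10 | step 9 | 2-hydroxy-4,5-dimethoxybenzaldehyde | COc1cc(O)c(C=O)cc1OC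
F0 | step 14 | none | none
A1 | alternative 1 | (Z)-4,6,7-trimethoxy-2-[5-methoxy-2,4-bis(tosyloxy)benzylidene]benzofuran-3(2H)-one | O=C1/C(=C/c2cc(OC)c(OS(=O)(=O)c3ccc(C)cc3)cc2OS(=O)(=O)c2ccc(C)cc2)Oc2c(OC)c(OC)cc(OC)c12
A2 | alternative 1 | 2-bromo-2-{bromo[5-methoxy-2,4-bis(tosyloxy)phenyl]methyl}-4,6,7-trimethoxybenzofuran-3(2H)-one (racemic anti adduct of bromine to the Z alkene, one enantiomer drawn) | O=C1[C@@](Br)([C@@H](Br)c2cc(OC)c(OS(=O)(=O)c3ccc(C)cc3)cc2OS(=O)(=O)c2ccc(C)cc2)Oc2c(OC)c(OC)cc(OC)c12
A3 | alternative 1 | 3-hydroxy-5,7,8-trimethoxy-2-[5-methoxy-2,4-bis(tosyloxy)phenyl]-4H-chromen-4-one | O=c1c(O)c(-c2cc(OC)c(OS(=O)(=O)c3ccc(C)cc3)cc2OS(=O)(=O)c2ccc(C)cc2)oc2c(OC)c(OC)cc(OC)c12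
A4 | alternative 2 | pentacarbonyl{[5-(benzyloxy)-6-[2,4-bis(benzyloxy)-5-methoxyphenyl]-4-oxo-4H-pyran-3-yl](methoxy)methylidene}chromium | COC(c1coc(-c2cc(OC)c(OCc3ccccc3)cc2OCc2ccccc2)c(OCc2ccccc2)c1=O)=[Cr](=C=O)(=C=O)(=C=O)(=C=O)=C=O
A5 | alternative 2 | methoxyacetylene | COC#C
A6 | alternative 2 | 3-(benzyloxy)-2-[2,4-bis(benzyloxy)-5-methoxyphenyl]-8-hydroxy-5,7-dimethoxy-4H-chromen-4-one | O=c1c(OCc2ccccc2)c(-c2cc(OC)c(OCc3ccccc3)cc2OCc2ccccc2)oc2c(O)c(OC)cc(OC)c12
A7 | alternative 3 | 2-ethynyl-3,5,7,8-tetramethoxy-4H-chromen-4-one | C#Cc1oc2c(OC)c(OC)cc(OC)c2c(=O)c1OC
A8 | alternative 3 | 1,4-dimethoxy-1,3-bis(trimethylsilyloxy)buta-1,3-diene (double-bond geometry not fixed) | COC=C(O[Si](C)(C)C)C=C(OC)O[Si](C)(C)C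
A9 | alternative 3 | 2-(2,4-dihydroxy-5-methoxyphenyl)-3,5,7,8-tetramethoxy-4H-chromen-4-one | O=c1c(OC)c(-c2cc(OC)c(O)cc2O)oc2c(OC)c(OC)cc(OC)c12
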